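Retrosynthesis: the two aryl O–CH2OMe bonds and the O–Si bond are cut first and the quinone is taken back to a 4-methoxy-1-naphthol. Ring B is then cut at C4–C3, C2–C1 and C1–C8a into an aryl(methoxy)carbene complex of Cr(CO)5, one CO ligand and a terminal alkyne. The alkyne ester is cut at the acyl C–O bond and the alkynol at the carbinol–alkyne C–C bond.
Enabling feature: ring B (C1–C4, C4a, C8a) has oxygen at C1 and C4, the C1'–C4' side chain at C2 beside the C1 oxygen, and hydrogen at C3. This is the pattern a terminal alkyne gives in a chromium carbene benzannulation.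
Forward order: ring A comes from hydroquinone, the side chain is built as an alkynol and acylated, and ring B is closed last from carbene, alkyne and CO. Oxidation and deprotection finish the route.
Stereochemistry: the only stereocenter, C1', is set by asymmetric transfer hydrogenation of a silyl ynone with an (R,R)-TsDPEN ruthenium catalyst. It is carried unchanged as its ester through the ring closure.

Key step: step 9

Remark: the benzannulation first gives the naphthol as its Cr(CO)3 complex. Stirring in air is assumed to remove the metal, so the metal-free naphthol is taken as the product of the key step.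

Step 1
Reactants: 1 hydroquinone
Product: 2 1,4-bis(methoxymethoxy)benzene
Conditions: NaH, MOMCl, DMF, 0 °C → rt
Reagents that add atoms: chloromethyl methyl ether, COCCl
Why: Double Williamson etherification of the bis-phenoxide with the reactive alpha-chloro ether gives the bis-acetal, whose OCH2OMe groups later direct ortho-lithiation.

Step 2
Reactants: 2 1,4-bis(methoxymethoxy)benzene; 3 hexacarbonylchromium
Product: 6 pentacarbonyl{[2,5-bis(methoxymethoxy)phenyl](methoxy)methylidene}chromium, via aryllithium 4 (not isolated), via lithium acylchromate 5 (not isolated)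
Conditions: n-BuLi, TMEDA, THF, 0 °C; Cr(CO)6, 0 °C → rt; then Me3OBF4, CH2Cl2, 0 °C
Reagents that add atoms: trimethyloxonium tetrafluoroborate, C[O+](C)C.F[B-](F)(F)F
Why: Directed ortho-metalation beside a MOM ether (all four ring C–H positions are equivalent), addition of the aryllithium to a CO ligand and O-methylation of the acylchromate make up the Fischer carbene synthesis.

Step 3
Reactants: 7 4-methylpent-3-enoic acid
Product: 9 N-methoxy-N,4-dimethylpent-3-enamide, via acyl imidazolide 8 (not isolated)
Conditions: CDI, CH2Cl2, rt; then MeNH(OMe)·HCl, rt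
Reagents that add atoms: N,O-dimethylhydroxylamine hydrochloride, CNOC.Cl
Why: Activation as the acyl imidazolide and aminolysis give the Weinreb amide under conditions mild enough to leave the beta,gamma-alkene in place.

Step 4
Reactants: 9 N-methoxy-N,4-dimethylpent-3-enamide
Product: 11 6-methyl-1-(trimethylsilyl)hept-5-en-1-yn-3-one, via lithium hemiaminal adduct 10 (not isolated)
Conditions: TMS-acetylene, n-BuLi, THF, −78 °C; then 9, −78 → 0 °C; cold 1 M HCl quench
Reagents that add atoms: ethynyltrimethylsilane, C#C[Si](C)(C)C
Why: In this Weinreb ketone synthesis the chelated tetrahedral adduct holds until the cold acidic quench, so the ynone forms without over-addition and the freed amine is protonated before it can add to the ynone.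

Step 5
Reactants: 11 6-methyl-1-(trimethylsilyl)hept-5-en-1-yn-3-one
Product: 12 (R)-6-methyl-1-(trimethylsilyl)hept-5-en-1-yn-3-ol
Conditions: Ru[(R,R)-TsDPEN](p-cymene) (16-electron amido complex, 1 mol %, no added base), i-PrOH, rt
Reagents that add atoms: none
Why: In the Noyori–Ikariya asymmetric transfer hydrogenation of an alkynyl ketone the Ru–H/N–H pair delivers hydrogen through a six-membered transition state in which the alkyne takes the place usually held by an aryl group, so the (R,R)-ligand should give the (R)-carbinol, the future C1'.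

Step 6
Reactants: 12 (R)-6-methyl-1-(trimethylsilyl)hept-5-en-1-yn-3-ol
Product: 13 (R)-6-methylhept-5-en-1-yn-3-ol
Conditions: K2CO3 (cat.), MeOH, 0 °C → rt
Reagents that add atoms: none
Why: Methanolysis of the alkynyl C–Si bond (protodesilylation) frees the terminal alkyne without touching the carbinol stereocenter.

Step 7
Reactants: 14 3-hydroxy-3-methylbutanoic acid
Product: 16 3-methyl-3-(triethylsilyloxy)butanoic acid, via bis-silylated acid 15 (not isolated)
Conditions: Et3SiOTf (2.3 equiv), 2,6-lutidine, CH2Cl2, −78 → 0 °C; then THF/H2O, rt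
Reagents that add atoms: triethylsilyl trifluoromethanesulfonate, CC[Si](CC)(CC)OS(=O)(=O)C(F)(F)F
Why: The silyl triflate silylates both the tertiary alcohol and the acid, and the labile silyl ester alone is hydrolysed by water, which leaves the tertiary silyl ether on the free acid.

Step 8
Reactants: 13 (R)-6-methylhept-5-en-1-yn-3-ol; 16 3-methyl-3-(triethylsilyloxy)butanoic acid
Product: 17 (R)-6-methylhept-5-en-1-yn-3-yl 3-methyl-3-(triethylsilyloxy)butanoate
Conditions: DCC, DMAP (cat.), CH2Cl2, 0 °C → rt
Reagents that add atoms: none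
Why: Steglich esterification acylates the carbinol oxygen, so no bond to the stereocenter is broken and the (R)-configuration is retained.

Step 9
Reactants: 6 pentacarbonyl{[2,5-bis(methoxymethoxy)phenyl](methoxy)methylidene}chromium; 17 (R)-6-methylhept-5-en-1-yn-3-yl 3-methyl-3-(triethylsilyloxy)butanoate
Product: 19 (R)-1-[1-hydroxy-4-methoxy-5,8-bis(methoxymethoxy)naphthalen-2-yl]-4-methylpent-3-en-1-yl 3-methyl-3-(triethylsilyloxy)butanoate, via tricarbonylchromium naphthol complex 18 (not isolated)
Conditions: 6 (1.3 equiv), THF (degassed), 50 °C, Ar; then air, rt; short silica pad, used at once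
Reagents that add atoms: none
Why: Thermal loss of one CO from the zerovalent chromium carbene 6 opens a site for alkyne 17, which inserts into the Cr=C bond with its CH terminus on the carbene carbon (C4–C3), and CO insertion at the new carbene carbon (C2–C1) gives a chromium-bound dienylketene. Ring B closes by 6-pi electrocyclisation of that ketene onto the one unsubstituted ortho carbon of the aryl group (C1–C8a), and tautomerisation gives the naphthol as its Cr(CO)3 complex 18, from which air removes the metal. This is a Dötz benzannulation, the standard reaction of aryl(alkoxy)carbene complexes of Cr(CO)5 with terminal alkynes, including alkynes that carry a propargylic oxygen substituent. No stereocenter is formed, and C1' lies outside the reacting atoms and is carried unchanged. The step needs regioselective insertion, which the size difference between the alkyne hydrogen and the branched propargylic carbon should secure by placing the larger group beside the CO-derived C1. It also needs benzannulation to win over indene or cyclobutenone formation, which a methoxy carbene in THF at moderate temperature favours, and the prenyl alkene should stay a spectator because trapping the vinylcarbene would require a bicyclo[2.1.0] product.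

Step 10
Reactants: 19 (R)-1-[1-hydroxy-4-methoxy-5,8-bis(methoxymethoxy)naphthalen-2-yl]-4-methylpent-3-en-1-yl 3-methyl-3-(triethylsilyloxy)butanoate
Product: 20 (R)-1-[5,8-bis(methoxymethoxy)-1,4-dioxo-1,4-dihydronaphthalen-2-yl]-4-methylpent-3-en-1-yl 3-methyl-3-(triethylsilyloxy)butanoate
Conditions: (NH4)2Ce(NO3)6 (2.2 equiv), MeCN/H2O, 0 °C, short reaction time
Reagents that add atoms: water, O
Why: Two-electron oxidation of the para-methoxyphenol by tetravalent cerium, attack of water at C4 and loss of methanol (oxidative demethylation) give the quinone, and the free phenol makes ring B far easier to oxidise than the bis-acetal ring A.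

Step 11
Reactants: 20 (R)-1-[5,8-bis(methoxymethoxy)-1,4-dioxo-1,4-dihydronaphthalen-2-yl]-4-methylpent-3-en-1-yl 3-methyl-3-(triethylsilyloxy)butanoate
Product: 21 beta-HIVS, (R)-1-(5,8-dihydroxy-1,4-dioxo-1,4-dihydronaphthalen-2-yl)-4-methylpent-3-en-1-yl 3-hydroxy-3-methylbutanoate
Conditions: 2 M aq. HCl, THF, 0 °C → rt
Reagents that add atoms: none
Why: Acid hydrolysis cleaves the two aryl MOM acetals, helped by the hydrogen bond each freed peri hydroxyl forms with a quinone carbonyl, and also the tertiary silyl ether, while the C1' ester on the electron-poor quinone ring resists ionisation.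

Compound list
1 | hydroquinone | Oc1ccc(O)cc1 | starting material
2 | 1,4-bis(methoxymethoxy)benzene | COCOc1ccc(OCOC)cc1 | intermediate
3 | hexacarbonylchromium | O=C=[Cr](=C=O)(=C=O)(=C=O)(=C=O)=C=O | starting material
4 | [2,5-bis(methoxymethoxy)phenyl]lithium (formed in the flask, not isolated) | [Li]c1cc(OCOC)ccc1OCOC | intermediate
5 | lithium pentacarbonyl{[2,5-bis(methoxymethoxy)phenyl](oxido)methylidene}chromate (formed in the flask, not isolated) | [Li+].[O-]C(=[Cr](=C=O)(=C=O)(=C=O)(=C=O)=C=O)c1cc(OCOC)ccc1OCOC | intermediate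
6 | pentacarbonyl{[2,5-bis(methoxymethoxy)phenyl](methoxy)methylidene}chromium | COC(=[Cr](=C=O)(=C=O)(=C=O)(=C=O)=C=O)c1cc(OCOC)ccc1OCOC | intermediate
7 | 4-methylpent-3-enoic acid | CC(C)=CCC(O)=O | starting material
8 | 1-(imidazol-1-yl)-4-methylpent-3-en-1-one (formed in the flask, not isolated) | CC(C)=CCC(=O)n1ccnc1 | intermediate
9 | N-methoxy-N,4-dimethylpent-3-enamide | CC(C)=CCC(=O)N(C)OC | intermediate
10 | lithium 3-[methoxy(methyl)amino]-6-methyl-1-(trimethylsilyl)hept-5-en-1-yn-3-olate (formed in the flask, not isolated) | CC(C)=CCC(O[Li])(N(C)OC)C#C[Si](C)(C)C | intermediate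
11 | 6-methyl-1-(trimethylsilyl)hept-5-en-1-yn-3-one | CC(C)=CCC(=O)C#C[Si](C)(C)C | intermediate
12 | (R)-6-methyl-1-(trimethylsilyl)hept-5-en-1-yn-3-ol | CC(C)=CC[C@@H](O)C#C[Si](C)(C)C | intermediate
13 | (R)-6-methylhept-5-en-1-yn-3-ol | CC(C)=CC[C@@H](O)C#C | intermediate
14 | 3-hydroxy-3-methylbutanoic acid | CC(C)(O)CC(O)=O | starting material
15 | triethylsilyl 3-methyl-3-(triethylsilyloxy)butanoate (formed in the flask, not isolated) | CC[Si](CC)(CC)OC(C)(C)CC(=O)O[Si](CC)(CC)CC | intermediate
16 | 3-methyl-3-(triethylsilyloxy)butanoic acid | CC[Si](CC)(CC)OC(C)(C)CC(O)=O | intermediate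
17 | (R)-6-methylhept-5-en-1-yn-3-yl 3-methyl-3-(triethylsilyloxy)butanoate | CC(C)=CC[C@@H](OC(=O)CC(C)(C)O[Si](CC)(CC)CC)C#C | intermediate
18 | tricarbonylchromium complex of 19, metal bound eta-6 to ring B, drawn as arene and Cr(CO)3 unit joined by a dot (formed in the flask, not isolated) | CC(C)=CC[C@@H](OC(=O)CC(C)(C)O[Si](CC)(CC)CC)c1cc(OC)c2c(OCOC)ccc(OCOC)c2c1O.O=C=[Cr](=C=O)=C=O | intermediate
19 | (R)-1-[1-hydroxy-4-methoxy-5,8-bis(methoxymethoxy)naphthalen-2-yl]-4-methylpent-3-en-1-yl 3-methyl-3-(triethylsilyloxy)butanoate | CC(C)=CC[C@@H](OC(=O)CC(C)(C)O[Si](CC)(CC)CC)c1cc(OC)c2c(OCOC)ccc(OCOC)c2c1O | intermediate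
20 | (R)-1-[5,8-bis(methoxymethoxy)-1,4-dioxo-1,4-dihydronaphthalen-2-yl]-4-methylpent-3-en-1-yl 3-methyl-3-(triethylsilyloxy)butanoate | CC(C)=CC[C@@H](OC(=O)CC(C)(C)O[Si](CC)(CC)CC)C1=CC(=O)c2c(OCOC)ccc(OCOC)c2C1=O | intermediate
21 | beta-HIVS, (R)-1-(5,8-dihydroxy-1,4-dioxo-1,4-dihydronaphthalen-2-yl)-4-methylpent-3-en-1-yl 3-hydroxy-3-methylbutanoate | CC(C)=CC[C@@H](OC(=O)CC(C)(C)O)C1=CC(=O)c2c(O)ccc(O)c2C1=O | target

Total step count: 11.
Longest linear sequence: 8 steps (steps 3, 4, 5, 6, 8, 9, 10, 11, from 4-methylpent-3-enoic acid). The carbene branch (steps 1, 2) and the acid branch (step 7) join at steps 9 and 8.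

Steps most likely to fail

1. Step 9. The propargylic acyloxy group may be lost or shifted while chromium is still bound. Possible paths are ionisation at the carbon that becomes benzylic to the Cr(CO)3-bound ring, elimination from the ortho-hydroxybenzylic ester toward a quinone methide, or acyl transfer to the new phenol. Indene or cyclobutenone formation may also compete. The fallback keeps the benzannulation but carries C1' as a silyl ether and attaches the ester afterwards. It sets out from 13 and comes back at 20. Alcohol 13 is silylated (TBSCl, imidazole, DMF) to (R)-tert-butyldimethyl[(6-methylhept-5-en-1-yn-3-yl)oxy]silane F1. Benzannulation of F1 with 6 (THF, 50 °C; then air) should pass through the tricarbonylchromium naphthol complex F2 to (R)-2-[1-(tert-butyldimethylsilyloxy)-4-methylpent-3-en-1-yl]-4-methoxy-5,8-bis(methoxymethoxy)naphthalen-1-ol F3. Oxidation with (NH4)2Ce(NO3)6 in MeCN/H2O should give (R)-2-[1-(tert-butyldimethylsilyloxy)-4-methylpent-3-en-1-yl]-5,8-bis(methoxymethoxy)naphthalene-1,4-dione F4. HF·pyridine in THF then frees (R)-2-(1-hydroxy-4-methylpent-3-en-1-yl)-5,8-bis(methoxymethoxy)naphthalene-1,4-dione F5. Steglich esterification of F5 with 16 (DCC, DMAP, CH2Cl2) returns to 20.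

2. Step 5. The C4 methylene of 11 is both allylic and alpha to the ynone, so the basic amido catalyst may move the C5–C6 alkene into conjugation before hydride transfer, and facial selectivity may be incomplete. The fallback sets the stereocenter by C–C bond formation and avoids the ynone. It does not set out from a numbered compound: it replaces 7 to 11 by commercial 3-(trimethylsilyl)prop-2-ynal F6 and comes back at 12. Brown allylation of F6 with (+)-B-allyldiisopinocampheylborane (the reagent from (−)-alpha-pinene, Et2O, −78 °C, oxidative work-up) should add allyl to the Re face and give (R)-1-(trimethylsilyl)hex-5-en-1-yn-3-ol F7. Cross metathesis of F7 with excess 2-methylbut-2-ene (second-generation Grubbs catalyst RuCl2(=CHPh)(H2IMes)(PCy3), CH2Cl2, rt) converts the vinyl end into the trisubstituted alkene and gives 12.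

3. Step 11. Under Brønsted acid the tertiary carbinol may lose water to give the 3-methylbut-2-enoate, the C1' ester may ionise, or the prenyl alkene may be protonated, all in competition with slow hydrolysis of the MOM acetals. The fallback avoids protic acid by using two orthogonal operations. It sets out from 20 and comes back at 21. Fluoride (HF·pyridine, THF/pyridine, 0 °C) removes the silyl ether to give (R)-1-[5,8-bis(methoxymethoxy)-1,4-dioxo-1,4-dihydronaphthalen-2-yl]-4-methylpent-3-en-1-yl 3-hydroxy-3-methylbutanoate F8. MgBr2·OEt2 in Et2O/CH2Cl2 (0 °C → rt, aqueous work-up) then cleaves the two peri MOM ethers by chelation to the quinone carbonyls and gives 21.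

Further compounds
F1 | step 9 | (R)-tert-butyldimethyl[(6-methylhept-5-en-1-yn-3-yl)oxy]silane | CC(C)=CC[C@@H](O[Si](C)(C)C(C)(C)C)C#C
F2 | step 9 | tricarbonylchromium complex of F3, drawn as arene and Cr(CO)3 unit joined by a dot | CC(C)=CC[C@@H](O[Si](C)(C)C(C)(C)C)c1cc(OC)c2c(OCOC)ccc(OCOC)c2c1O.O=C=[Cr](=C=O)=C=O
F3 | step 9 | (R)-2-[1-(tert-butyldimethylsilyloxy)-4-methylpent-3-en-1-yl]-4-methoxy-5,8-bis(methoxymethoxy)naphthalen-1-ol | CC(C)=CC[C@@H](O[Si](C)(C)C(C)(C)C)c1cc(OC)c2c(OCOC)ccc(OCOC)c2c1O
F4 | step 9 | (R)-2-[1-(tert-butyldimethylsilyloxy)-4-methylpent-3-en-1-yl]-5,8-bis(methoxymethoxy)naphthalene-1,4-dione | CC(C)=CC[C@@H](O[Si](C)(C)C(C)(C)C)C1=CC(=O)c2c(OCOC)ccc(OCOC)c2C1=O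
F5 | step 9 | (R)-2-(1-hydroxy-4-methylpent-3-en-1-yl)-5,8-bis(methoxymethoxy)naphthalene-1,4-dione | CC(C)=CC[C@@H](O)C1=CC(=O)c2c(OCOC)ccc(OCOC)c2C1=O
F6 | step 5 | 3-(trimethylsilyl)prop-2-ynal | O=CC#C[Si](C)(C)C
F7 | step 5 | (R)-1-(trimethylsilyl)hex-5-en-1-yn-3-ol | C=CC[C@@H](O)C#C[Si](C)(C)C
F8 | step 11 | (R)-1-[5,8-bis(methoxymethoxy)-1,4-dioxo-1,4-dihydronaphthalen-2-yl]-4-methylpent-3-en-1-yl 3-hydroxy-3-methylbutanoate | CC(C)=CC[C@@H](OC(=O)CC(C)(C)O)C1=CC(=O)c2c(OCOC)ccc(OCOC)c2C1=O
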